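The plan cuts C8–C8a and C4a–C5. It exploits two features. Carbons C5–C8 of ring A (C4a, C5–C8, C8a) carry the 1,3-oxygen pattern of an acetoacetate unit. The heterocycle O1–C2(OAr)–C3–C4(=O) is mirrored in a symmetrical 2,6-diaryloxy-4-pyranone. In one flask the CH2 end of a prenyloxy silyloxydiene replaces one aryloxy group of the silyl-activated pyranone. Base then acylates the pyranone α-carbon with the ester, which closes and aromatises ring A with 5-OH and 7-O-prenyl already distinct. The pyranone is made from a bis(aryloxy)diynone, so its ring closure never passes through a tetrahedral ester adduct that could shed phenol. Buffered fluoride ends the route.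

Key step: step 7

Remark: the target has no stereocentre and no stereogenic double bond, so it is achiral, no enantiomer has to be chosen, and the enoate and diene geometries drawn below disappear on aromatisation.

Step 1
Reactants: 1 hydroquinone
Product: 2 4-(triisopropylsilyloxy)phenol
Conditions: 1 (3 equiv), TIPSCl (1 equiv), imidazole (1.2 equiv), DMF, 0 °C → rt; excess 1 washed out with water
Reagents that add atoms: triisopropylsilyl chloride, CC(C)[Si](Cl)(C(C)C)C(C)C
Why: Imidazole-mediated O-silylation of a symmetrical diphenol, where excess 1 suppresses the bis-ether and the bulky TIPS group is chosen to survive carbonate, butyllithium, silyl triflate and amide base later.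

Step 2
Reactants: 2 4-(triisopropylsilyloxy)phenol; 3 trichloroethylene
Product: 4 (E)-1-(1,2-dichlorovinyloxy)-4-(triisopropylsilyloxy)benzene
Conditions: 3 (2 equiv), K2CO3 (1.5 equiv), DMF, 60 °C
Reagents that add atoms: none
Why: Net nucleophilic vinylic substitution of trichloroethylene by a phenoxide is the standard entry to aryl (E)-1,2-dichlorovinyl ethers, and the hindered silyl ether should tolerate anhydrous carbonate.

Step 3
Reactants: 4 (E)-1-(1,2-dichlorovinyloxy)-4-(triisopropylsilyloxy)benzene (2 equiv); 5 N-methoxy-N-methylcarbamoyl chloride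
Product: 8 1,5-bis[4-(triisopropylsilyloxy)phenoxy]penta-1,4-diyn-3-one, via lithium aryloxyacetylide 6 (not isolated), via alkynyl Weinreb amide 7 (not isolated)
Conditions: n-BuLi (2.1 equiv per 4), THF, −78 → −40 °C; 5 (0.48 equiv per 4), −78 → −10 °C; inverse quench into cold 1 M HCl/Et2O
Reagents that add atoms: none
Why: Dehydrochlorination and chlorine–lithium exchange of a dichlorovinyl ether give the lithium ynolate ether, and two acyl substitutions on the carbonyl-dication equivalent 5 (Weinreb ketone synthesis) stop at the chelated adduct, so the ketone appears only on the acidic quench, which also keeps the released amine protonated.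

Step 4
Reactants: 8 1,5-bis[4-(triisopropylsilyloxy)phenoxy]penta-1,4-diyn-3-one
Product: 10 2,6-bis[4-(triisopropylsilyloxy)phenoxy]-4H-pyran-4-one, via aryl 3-oxopent-4-ynoate 9 (not isolated)
Conditions: H2O (1.0 equiv), Ph3PAuNTf2 (2 mol%), CH2Cl2–dioxane, 0 °C → rt
Reagents that add atoms: water, O
Why: Hydrative cyclisation of a 1,4-diyn-3-one to a 4-pyranone, in which the push–pull alkyne takes up water only at its aryloxy-bearing carbon to give 9 and the ester carbonyl oxygen then closes 6-endo-dig on the second activated ynone (as known for 3-oxoalk-4-ynoates with non-cleavable esters), so that, unlike dehydration of a diaryl 3-oxoglutarate, no adduct forms that could expel the phenol and end as a 4-hydroxy-2-pyranone.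

Step 5
Reactants: 11 prenol (3-methylbut-2-en-1-ol); 12 methyl but-2-ynoate
Product: 13 methyl (E)-3-(3-methylbut-2-enyloxy)but-2-enoate
Conditions: PMe3 (10 mol%), CH2Cl2, 0 °C → rt
Reagents that add atoms: none
Why: Trialkylphosphine-catalysed oxa-Michael addition of an alcohol to an alkynoate should give the favoured (E)-β-alkoxy enoate under neutral conditions, which spare acid-sensitive prenol and stay far below the onset of the Claisen rearrangement of this allyl vinyl ether.

Step 6
Reactants: 13 methyl (E)-3-(3-methylbut-2-enyloxy)but-2-enoate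
Product: 15 (Z)-1-methoxy-3-(3-methylbut-2-enyloxy)-1-(trimethylsilyloxy)buta-1,3-diene, via lithium dienolate 14 (not isolated)
Conditions: LDA (commercial solution, 1.1 equiv), THF, −78 °C; TMSCl (1.3 equiv), −78 → −30 °C; volatiles removed at ≤0 °C, cold pentane, filtration under argon, used at once
Reagents that add atoms: trimethylsilyl chloride, C[Si](C)(C)Cl
Why: Kinetic γ-deprotonation of a 3-alkoxycrotonate through the chelated s-cis ester, followed by O-silylation, is the standard preparation of 1,3-dialkoxy-1-silyloxydienes, and the cold non-aqueous isolation should outrun both hydrolysis and the [3,3] shift.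

Step 7
Reactants: 10 2,6-bis[4-(triisopropylsilyloxy)phenoxy]-4H-pyran-4-one; 15 (Z)-1-methoxy-3-(3-methylbut-2-enyloxy)-1-(trimethylsilyloxy)buta-1,3-diene
Product: 17 5-hydroxy-7-(3-methylbut-2-enyloxy)-2-[4-(triisopropylsilyloxy)phenoxy]-4H-chromen-4-one, via pyranonyl enoate 16 (not isolated)
Conditions: TMSOTf (0.3 equiv), 2,6-di-tert-butyl-4-methylpyridine (0.1 equiv), CH2Cl2, −78 °C, slow addition of 15 (1.05 equiv), → −40 °C; then LiHMDS (1.4 equiv), THF, −78 → 0 °C; AcOH quench
Reagents that add atoms: none
Why: Proposed new method: TMSOTf silylates the C4 carbonyl oxygen of 10 to a 4-silyloxy-2,6-diaryloxypyrylium ion, the CH2 terminus of 15 adds to C6 (the future C8a) to make C8–C8a, and the resulting ketal expels its aryloxy group as the aryl trimethylsilyl ether, which restores the pyranone in 16 and returns the silyl triflate, so the promoter is only a carrier. LiHMDS then removes a C8 proton, acidified by both the pyranone and the β-alkoxyacrylate, and the α-carbon C4a of the extended enolate attacks the ester carbonyl, held cis to C8 by the E-enoate, in a 6-(enolexo)-exo-trig Dieckmann-type closure that makes C4a–C5, after which loss of methoxide and enolisation of the cyclohexadienone give aromatic ring A with the chelated 5-OH. The closest known reaction types are silyl-triflate-promoted Mukaiyama–Michael additions of silyl ketene acetals to 4-pyranones and chromones, addition–elimination of carbon nucleophiles on 2,6-dialkoxy-4-pyranones, and aromatising annulations of 1,3-dioxygenated silyloxydienes with haloquinones. No stereocentre is created and the geometry of 15 vanishes on aromatisation. The step needs γ- over α-attack, secured by the larger terminal coefficient and hindered α-carbon of a silyl dienolate, and it needs single substitution, secured by one equivalent of slowly added 15, by preferential silylation of the more Lewis-basic carbonyl of 10 under substoichiometric promoter and later by the anionic state of the product, while the equivalence of C2 and C6 in 10 removes any regiochemical choice. The hindered pyridine scavenges triflic acid so that the enol prenyl ether survives, and the low temperature keeps the allyl vinyl ether of 15 ahead of its [3,3] shift.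

Step 8
Reactants: 17 5-hydroxy-7-(3-methylbut-2-enyloxy)-2-[4-(triisopropylsilyloxy)phenoxy]-4H-chromen-4-one
Product: 18 5-hydroxy-2-(4-hydroxyphenoxy)-7-(3-methylbut-2-enyloxy)-4H-chromen-4-one
Conditions: TBAF (1.1 equiv), AcOH (1.2 equiv), THF, 0 °C
Reagents that add atoms: none
Why: Fluoride cleavage of a phenolic silyl ether, buffered with acetic acid so that no basic fluoride, hydroxide or free phenoxide attacks the vinylogous carbonate carbon C2, and the prenyl ether is untouched.

Compound list
1 | hydroquinone | Oc1ccc(O)cc1 | starting material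
2 | 4-(triisopropylsilyloxy)phenol | Oc1ccc(O[Si](C(C)C)(C(C)C)C(C)C)cc1 | intermediate
3 | trichloroethylene | ClC=C(Cl)Cl | starting material
4 | (E)-1-(1,2-dichlorovinyloxy)-4-(triisopropylsilyloxy)benzene | Cl/C=C(/Cl)Oc1ccc(O[Si](C(C)C)(C(C)C)C(C)C)cc1 | intermediate
5 | N-methoxy-N-methylcarbamoyl chloride | CON(C)C(Cl)=O | starting material
6 | lithium [4-(triisopropylsilyloxy)phenoxy]acetylide | [Li]C#COc1ccc(O[Si](C(C)C)(C(C)C)C(C)C)cc1 | intermediate
7 | N-methoxy-N-methyl-3-[4-(triisopropylsilyloxy)phenoxy]prop-2-ynamide | CON(C)C(=O)C#COc1ccc(O[Si](C(C)C)(C(C)C)C(C)C)cc1 | intermediate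
8 | 1,5-bis[4-(triisopropylsilyloxy)phenoxy]penta-1,4-diyn-3-one | O=C(C#COc1ccc(O[Si](C(C)C)(C(C)C)C(C)C)cc1)C#COc1ccc(O[Si](C(C)C)(C(C)C)C(C)C)cc1 | intermediate
9 | 4-(triisopropylsilyloxy)phenyl 3-oxo-5-[4-(triisopropylsilyloxy)phenoxy]pent-4-ynoate | O=C(CC(=O)C#COc1ccc(O[Si](C(C)C)(C(C)C)C(C)C)cc1)Oc1ccc(O[Si](C(C)C)(C(C)C)C(C)C)cc1 | intermediate
10 | 2,6-bis[4-(triisopropylsilyloxy)phenoxy]-4H-pyran-4-one | O=c1cc(Oc2ccc(O[Si](C(C)C)(C(C)C)C(C)C)cc2)oc(Oc2ccc(O[Si](C(C)C)(C(C)C)C(C)C)cc2)c1 | intermediate
11 | prenol (3-methylbut-2-en-1-ol) | CC(C)=CCO | starting material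
12 | methyl but-2-ynoate | CC#CC(=O)OC | starting material
13 | methyl (E)-3-(3-methylbut-2-enyloxy)but-2-enoate | COC(=O)/C=C(\C)OCC=C(C)C | intermediate
14 | lithium (E)-1-methoxy-3-(3-methylbut-2-enyloxy)buta-1,3-dien-1-olate | CO/C(O[Li])=C/C(=C)OCC=C(C)C | intermediate
15 | (Z)-1-methoxy-3-(3-methylbut-2-enyloxy)-1-(trimethylsilyloxy)buta-1,3-diene | CO/C(O[Si](C)(C)C)=C/C(=C)OCC=C(C)C | intermediate
16 | methyl (E)-3-(3-methylbut-2-enyloxy)-4-{4-oxo-6-[4-(triisopropylsilyloxy)phenoxy]-4H-pyran-2-yl}but-2-enoate | COC(=O)/C=C(\Cc1cc(=O)cc(Oc2ccc(O[Si](C(C)C)(C(C)C)C(C)C)cc2)o1)OCC=C(C)C | intermediate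
17 | 5-hydroxy-7-(3-methylbut-2-enyloxy)-2-[4-(triisopropylsilyloxy)phenoxy]-4H-chromen-4-one | CC(C)=CCOc1cc(O)c2c(=O)cc(Oc3ccc(O[Si](C(C)C)(C(C)C)C(C)C)cc3)oc2c1 | intermediate
18 | 5-hydroxy-2-(4-hydroxyphenoxy)-7-(3-methylbut-2-enyloxy)-4H-chromen-4-one | CC(C)=CCOc1cc(O)c2c(=O)cc(Oc3ccc(O)cc3)oc2c1 | target

Total step count: 8. Longest linear sequence: 6 steps (1, 2, 3, 4, 7, 8). Steps 5 and 6 form the second branch.

Steps most likely to fail

Step 7. Several processes could defeat the annulation:
- the diene may attack at C4 or through its α-carbon;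
- a second displacement may occur at C2;
- the prenyl–oxygen bond may ionise at the oxocarbenium stage;
- the diene may undergo its [3,3] shift before it is consumed;
- O-silylation of the extended enolate may stall the acylation.

The fallback uses the established displacement on 2-sulfonylchromones. It sets out from 2 and comes back at 17. Commercial 2,4,6-trihydroxyacetophenone is alkylated at its unchelated 4-OH with prenyl bromide (K2CO3, acetone) to 1-[2,6-dihydroxy-4-(3-methylbut-2-enyloxy)phenyl]ethan-1-one F1. Excess t-BuOK and CS2 in THF convert this into 4,5-dihydroxy-7-(3-methylbut-2-enyloxy)-2H-chromene-2-thione F2. S-Methylation (MeI, K2CO3, acetone) gives 5-hydroxy-2-(methylsulfanyl)-7-(3-methylbut-2-enyloxy)-4H-chromen-4-one F3. Molybdate-catalysed H2O2, which spares trisubstituted alkenes, gives 5-hydroxy-2-(methylsulfonyl)-7-(3-methylbut-2-enyloxy)-4H-chromen-4-one F4. Phenol 2 with K2CO3 in DMF then displaces the sulfinate at C2 by addition–elimination to give 17.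

Step 4. A second hydration may outrun ring closure and open the chain, or catalyst turnover may be slow on the very polar ynones. The fallback sets out from 8 and comes back at 10. It replaces π-acid catalysis by vinylic substitution with chloride as the leaving group. Anhydrous HCl (2 equiv, dioxane/CH2Cl2, −40 °C) adds to both ynol ethers, as it does to simple alkoxyalkynes, to give 1,5-dichloro-1,5-bis[4-(triisopropylsilyloxy)phenoxy]penta-1,4-dien-3-one F5 as a mixture of double-bond isomers. One equivalent of water with Et3N in THF replaces one chloride. The oxygen of the resulting β-keto ester enolate then displaces the other chloride intramolecularly. Chloride leaves in preference to aryloxide at each stage, so both aryloxy groups stay.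

Step 3. The released N,O-dimethylhydroxylamine may add in conjugate fashion during the quench, the adduct may collapse early and suffer over-addition, or the diynone may be lost by hydrolysis on isolation. The fallback sets out from 4 (through acetylide 6) and comes back at 8. It replaces acyl substitution by addition and oxidation. Acetylide 6 is added to ethyl formate (0.5 equiv, −78 °C) to give 1,5-bis[4-(triisopropylsilyloxy)phenoxy]penta-1,4-diyn-3-ol F6, which is worked up under neutral conditions. MnO2 in CH2Cl2 oxidises it to 8, which is filtered and used directly, and no amine is ever present.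

Further compounds
F1 | step 7 | 1-[2,6-dihydroxy-4-(3-methylbut-2-enyloxy)phenyl]ethan-1-one | CC(=O)c1c(O)cc(OCC=C(C)C)cc1O
F2 | step 7 | 4,5-dihydroxy-7-(3-methylbut-2-enyloxy)-2H-chromene-2-thione | Oc1cc(=S)oc2cc(OCC=C(C)C)cc(O)c12
F3 | step 7 | 5-hydroxy-2-(methylsulfanyl)-7-(3-methylbut-2-enyloxy)-4H-chromen-4-one | CSc1cc(=O)c2c(O)cc(OCC=C(C)C)cc2o1
F4 | step 7 | 5-hydroxy-2-(methylsulfonyl)-7-(3-methylbut-2-enyloxy)-4H-chromen-4-one | CS(=O)(=O)c1cc(=O)c2c(O)cc(OCC=C(C)C)cc2o1
F5 | step 4 | 1,5-dichloro-1,5-bis[4-(triisopropylsilyloxy)phenoxy]penta-1,4-dien-3-one (mixture of double-bond isomers) | O=C(C=C(Cl)Oc1ccc(O[Si](C(C)C)(C(C)C)C(C)C)cc1)C=C(Cl)Oc1ccc(O[Si](C(C)C)(C(C)C)C(C)C)cc1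
F6 | step 3 | 1,5-bis[4-(triisopropylsilyloxy)phenoxy]penta-1,4-diyn-3-ol | OC(C#COc1ccc(O[Si](C(C)C)(C(C)C)C(C)C)cc1)C#COc1ccc(O[Si](C(C)C)(C(C)C)C(C)C)cc1
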